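The data are calculated with constants of no real substance; the scatter is artificial.

| setting | north-east | flask |
|---|---|---|
| starting material | 0.020 M | 0.020 M |
| second substrate | 1 equiv | 1.00 equiv |
| reagent | 1 equiv | 1.00 equiv |
| capture agent | 1 mM | 1.00 mM |
| free catalyst | 0.75 mol% | 0.5 mol% |
| remark | run made earlier |  |

north-east run (percent of the starting material charged): time / h: target / % = 1.50: 27.2; 3.00: 34.6; 5.00: 37.4; 6.00: 37.3; 8.00: 37.8; 10.0: 38.5; 12.0: 38.2

(readings scatter by 0.3 percentage points)

- apparent order in second substrate when 30 % of the starting material are converted (percent change of the rate of making target for one percent more second substrate charged)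

Divide where the north-east run ended by the catalyst it was given.

N = 38.2 % / 0.75 mol% = 50.9

This reading is the turnover budget, or turnover number: target made per catalyst charged before a run stops.

Now turn the question round. An order near one asks that the flask reach the mark well inside its budget, with its catalyst still working. The north-east readings flatten at 38.2 %, above the mark of 30 %. Carry the budget to the flask:

N × 0.5 mol% = 25.5 %

By my reckoning the budget of the flask stops 4.5 percentage points short of the mark. If the flask arrives at all, it arrives as its catalyst dies, and there any small loss of budget should cut the rate steeply. So I expect a large order, negative if second substrate costs budget; with [second substrate] never varied, that sign is my guess.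

The forecast differs: it gives 1, on the ground that “A bimolecular step suggests about 1”.

The flask gives −3.4.

    starting material + free catalyst ⇌ catalyst intermediate A (K = 130 /M, k = 104 /M/min)
    reagent + catalyst intermediate A → free catalyst + target (k = 107 /M/min)
    second substrate + free catalyst ⇌ catalyst intermediate B (K = 1470 /M, k = 74.6 /M/min)
    reagent + catalyst intermediate B → free catalyst + second product (k = 437 /M/min)
    catalyst intermediate A + capture agent → trapped intermediate (k = 21.3 /M/min)

Up to 4.00 h the flask ran both rounds, making target through catalyst intermediate A and second product through catalyst intermediate B, the latter with 89 % of its turnover up to 40.0 h done, while trapped intermediate took up 85.3 % of the catalyst. The flask passed the mark at 4.29 h, making target at 2.52 × 10⁻⁴ M/h, and by 20.0 h trapped intermediate held >99.9 % of the catalyst, with target at 32.0 %. The flask's own budget was thus 64.0, more than N, and the mark lay 2 points below its end. With twice the free catalyst of this flask, N gives 50.9 %, clear of the mark, and the rate at the mark is multiplied by 8.95.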